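**Overview**

- Retrosynthesis: ring A of the flavone is cut at C8–C8a, C5–C6, C7–C8 and C4a–C5, which leads back to a 6-aryl-2-(diazoacetyl)-4-pyranone and triisopropylsiloxyacetylene. The pyranone (ring C) is then cut at its ring oxygen and at the two C–C bonds made by Claisen condensations, back to an aryl methyl ketone, ethyl acetate and diethyl oxalate.
- Enabling feature: ring A (C4a–C5–C6–C7–C8–C8a) is a resorcinol with OH at C5 and C7 and H at C6 and C8, fused to ring C through C4a=C8a. That bond is the C3=C2 alkene of a monocyclic 4-pyranone, and a phenol with a meta oxygen is what a vinylketene and an ynol ether deliver.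
- Forward: ring B is bought as 2-hydroxy-4,5-dimethoxyacetophenone and receives its C3 oxygen by bromination, borylation and oxidation. Two Claisen condensations and an acid cyclodehydration close ring C as a pyranone ester, which is turned into the diazoketone.
- Ring A is annulated last in one pot (Wolff rearrangement, ketene/alkyne [2+2], 4π opening, 6π closure, aromatization); desilylation and hydrogenolysis finish the synthesis.
- Stereochemistry: the target has no stereocenter, so nothing has to be set or kept.

Key step: step 13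

Remark: flavone numbering (O1, C2 to C8a, primed numbers for ring B) is used for 24–27; the monocyclic pyranones 11–15 and 21–23 are numbered O1, C2 (carbon bearing the carboxyl-derived group), C3, C4 (C=O), C5, C6 (aryl-bearing carbon).

**Route**

Step 1
Reactants: 1 2-hydroxy-4,5-dimethoxyacetophenone
Product: 2 3-bromo-2-hydroxy-4,5-dimethoxyacetophenone
Conditions: NBS (1.05 equiv), MeCN, 0 °C to 20 °C
Reagents that add atoms: N-bromosuccinimide, O=C1CCC(=O)N1Br
Why: Electrophilic aromatic bromination: C3 is the only position ortho or para to the phenol and is also ortho to the C4 methoxy group, whereas C6 sits next to the deactivating acetyl group, so a single monobromide is expected.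

Step 2
Reactants: 2 3-bromo-2-hydroxy-4,5-dimethoxyacetophenone
Product: 3 3-bromo-2,4,5-trimethoxyacetophenone
Conditions: MeI, K2CO3, DMF, 50 °C
Reagents that add atoms: iodomethane, CI
Why: Williamson ether synthesis: K2CO3 in DMF breaks the hydrogen bond of the chelated phenol and the phenoxide is methylated on oxygen, the ketone not being enolized by carbonate.

Step 3
Reactants: 3 3-bromo-2,4,5-trimethoxyacetophenone
Product: 4 1-[2,4,5-trimethoxy-3-(4,4,5,5-tetramethyl-1,3,2-dioxaborolan-2-yl)phenyl]ethanone
Conditions: B2pin2, Pd(OAc)2 (3 mol%), SPhos (6 mol%), KOAc, 1,4-dioxane, 90 °C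
Reagents that add atoms: bis(pinacolato)diboron, CC1(C)OB(OC1(C)C)B1OC(C)(C)C(C)(C)O1
Why: Miyaura borylation: the bulky, electron-rich biarylphosphine lets zerovalent palladium insert into the C–Br bond flanked by two methoxy groups, and the weak acetate base leaves the enolizable methyl ketone untouched.

Step 4
Reactants: 4 1-[2,4,5-trimethoxy-3-(4,4,5,5-tetramethyl-1,3,2-dioxaborolan-2-yl)phenyl]ethanone
Product: 5 3-hydroxy-2,4,5-trimethoxyacetophenone
Conditions: KHSO5 (as 2KHSO5·KHSO4·K2SO4, 1.1 equiv), acetone/H2O, 0 °C, 15 min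
Reagents that add atoms: potassium peroxymonosulfate, [K+].[O-]S(=O)(=O)OO
Why: Oxidation of an arylboronate by a peroxide (1,2-shift of the aryl group from boron to oxygen, then hydrolysis), which is much faster than any attack of the oxidant on the ketone or the ring.

Step 5
Reactants: 5 3-hydroxy-2,4,5-trimethoxyacetophenone
Product: 6 3-benzyloxy-2,4,5-trimethoxyacetophenone
Conditions: BnBr, K2CO3, DMF, 50 °C
Reagents that add atoms: benzyl bromide, BrCc1ccccc1
Why: Williamson ether synthesis on the phenoxide, which marks the C3 oxygen with a group that can later be removed without touching the three methyl ethers.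

Step 6
Reactants: 6 3-benzyloxy-2,4,5-trimethoxyacetophenone; 7 ethyl acetate
Product: 8 1-(3-benzyloxy-2,4,5-trimethoxyphenyl)butane-1,3-dione
Conditions: NaH (2.5 equiv), 7 (5 equiv), THF, reflux; then 1 M HCl
Reagents that add atoms: none
Why: Crossed Claisen condensation of the methyl ketone enolate with ethyl acetate, driven to completion by deprotonation of the 1,3-diketone formed.

Step 7
Reactants: 8 1-(3-benzyloxy-2,4,5-trimethoxyphenyl)butane-1,3-dione; 9 diethyl oxalate
Product: 11 ethyl 6-(3-benzyloxy-2,4,5-trimethoxyphenyl)-4-oxo-4H-pyran-2-carboxylate, via triketo ester 10 (not isolated)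
Conditions: NaOEt (2.2 equiv), EtOH, 0 °C to 20 °C; then HCl in EtOH, 60 °C
Reagents that add atoms: none
Why: Claisen acylation of the diketone by the non-enolizable oxalate ends at the terminal methyl group because only that product forms a stable doubly enolized salt (acylation at the central carbon is reversible), and acid then closes ring C by attack of the aryl ketone enol oxygen on the α-keto ester carbonyl and loss of water (cyclodehydration of a 1,3,5-tricarbonyl compound to a 4-pyranone), ethanolic HCl at 60 °C being too mild to cleave the benzyl ether.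

Step 8
Reactants: 11 ethyl 6-(3-benzyloxy-2,4,5-trimethoxyphenyl)-4-oxo-4H-pyran-2-carboxylate
Product: 12 6-(3-benzyloxy-2,4,5-trimethoxyphenyl)-4-oxo-4H-pyran-2-carboxylic acid
Conditions: LiOH (1.1 equiv), THF/H2O, 0 °C; then 1 M HCl to pH 2
Reagents that add atoms: lithium hydroxide, [Li+].[OH-]
Why: Saponification: the ester on the electron-poor pyranone C2 is cleaved at 0 °C by one equivalent of hydroxide, and any reversible hydroxide opening of the pyranone is undone on acidification.

Step 9
Reactants: 12 6-(3-benzyloxy-2,4,5-trimethoxyphenyl)-4-oxo-4H-pyran-2-carboxylic acid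
Product: 13 6-(3-benzyloxy-2,4,5-trimethoxyphenyl)-4-oxo-4H-pyran-2-carbonyl chloride
Conditions: (COCl)2, DMF (cat.), CH2Cl2, 0 °C to 20 °C; evaporation
Reagents that add atoms: oxalyl chloride, O=C(Cl)C(=O)Cl
Why: Acid chloride formation through the chloroiminium salt made from DMF and oxalyl chloride, under anhydrous conditions that spare the benzyl ether and the pyranone.

Step 10
Reactants: 13 6-(3-benzyloxy-2,4,5-trimethoxyphenyl)-4-oxo-4H-pyran-2-carbonyl chloride; 14 trimethylsilyldiazomethane
Product: 15 2-(diazoacetyl)-6-(3-benzyloxy-2,4,5-trimethoxyphenyl)-4H-pyran-4-one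
Conditions: 14 (2 equiv), MeCN/THF (1:1), 0 °C to 20 °C, dark
Reagents that add atoms: none
Why: Acylation of a diazoalkane by an acid chloride (first stage of the Arndt–Eistert sequence): the nucleophilic diazo carbon of 14 attacks the carbonyl group, chloride removes silicon, and the second equivalent of 14 takes up adventitious HCl.

Step 11
Reactants: 16 trimethylsilylacetylene
Product: 19 triisopropyl[(trimethylsilyl)ethynyloxy]silane, via lithium (trimethylsilyl)acetylide 17 (not isolated), via lithium (trimethylsilyl)ethynolate 18 (not isolated)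
Conditions: n-BuLi, THF, −78 °C; LiOOt-Bu (from t-BuOOH and LiN(SiMe3)2), −78 °C to 0 °C; i-Pr3SiOTf, −78 °C to 0 °C
Reagents that add atoms: tert-butyl hydroperoxide, CC(C)(C)OO; triisopropylsilyl trifluoromethanesulfonate, CC(C)[Si](OS(=O)(=O)C(F)(F)F)(C(C)C)C(C)C
Why: The lithium acetylide displaces tert-butoxide from the peroxide oxygen of LiOOt-Bu to give the ynolate (oxidation of an acetylide to an ynolate), and the bulky silyl triflate then captures the ambident ynolate on oxygen and not on carbon.

Step 12
Reactants: 19 triisopropyl[(trimethylsilyl)ethynyloxy]silane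
Product: 20 triisopropylsiloxyacetylene
Conditions: K2CO3 (0.1 equiv), MeOH/THF, 0 °C, short contact; pentane extraction
Reagents that add atoms: none
Why: Base-catalysed methanolysis of an alkynyl C–Si bond (protodesilylation of an alkynylsilane): methoxide attacks the small trimethylsilyl group on the sp carbon far faster than the hindered triisopropylsilyl group on oxygen.

Step 13
Reactants: 15 2-(diazoacetyl)-6-(3-benzyloxy-2,4,5-trimethoxyphenyl)-4H-pyran-4-one; 20 triisopropylsiloxyacetylene
Product: 25 3'-benzyloxy-5-hydroxy-2',4',5'-trimethoxy-7-(triisopropylsiloxy)flavone, via pyranonylketene 21 (not isolated), via siloxycyclobutenone 22 (not isolated), via dienylketene 23 (not isolated), via cyclohexadienone 24 (not isolated)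
Conditions: 20 (2 equiv), hν (400–450 nm LED), ClCH2CH2Cl, 20 °C; then PhMe, 110 °C
Reagents that add atoms: none
Why: Light expels N2 from 15 and the pyranonyl group shifts to the carbene carbon (Wolff rearrangement, which makes C8–C8a), giving ketene 21, a vinylketene whose alkene is the pyranone C2=C3 bond. The ynol ether 20 adds across the ketene C=C in a [2+2] cycloaddition (C5–C6 and C7–C8) to give cyclobutenone 22; on warming this opens by a reversible 4π-electrocyclic step to dienylketene 23, ring A closes by 6π-electrocyclization of the ketene carbon onto pyranone C3 (C4a–C5), and enolization of cyclohexadienone 24 gives the chelated C5 phenol. The closest known reaction type is the Danheiser benzannulation in its photochemical Wolff variant, in which aryl, heteroaryl and alkenyl α-diazoketones and triisopropylsiloxyalkynes give resorcinol monosilyl ethers; the 4-pyranone alkene is a vinylogous ester with little aromatic stabilization to lose and its C3 is the nucleophilic enol-ether carbon, matched to the electrophilic ketene carbon, so the closure should be no harder than in those cases. No stereocenter remains in 25, the sp3 carbons of 22 and 24 being transient. The selectivity needed is the orientation of the [2+2]: the polarization of the ynol ether sends its unsubstituted, nucleophilic carbon to the ketene carbonyl carbon, which puts the siloxy group meta to the new phenol (C7), while the site of closure is fixed because C2 of the pyranone has only C3 as a carbon neighbour, the other being O1. Irradiation at 400–450 nm addresses the long-wavelength band of the diazoketone and keeps the arylpyranone chromophore, which absorbs at shorter wavelength, out of play.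

Step 14
Reactants: 25 3'-benzyloxy-5-hydroxy-2',4',5'-trimethoxy-7-(triisopropylsiloxy)flavone
Product: 26 3'-benzyloxy-5,7-dihydroxy-2',4',5'-trimethoxyflavone
Conditions: Bu4NF (1.1 equiv), AcOH (1.1 equiv), THF, 0 °C
Reagents that add atoms: none
Why: Fluoride-induced cleavage of an aryl silyl ether, fast because the 7-oxygen is a vinylogous carboxylate leaving group, with acetic acid as buffer so that no free phenoxide builds up.

Step 15
Reactants: 26 3'-benzyloxy-5,7-dihydroxy-2',4',5'-trimethoxyflavone
Product: 27 5,7,3'-trihydroxy-2',4',5'-trimethoxyflavone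
Conditions: H2 (1 atm), 10% Pd/C, EtOAc/MeOH, 20 °C
Reagents that add atoms: none
Why: Catalytic hydrogenolysis of a benzyl aryl ether, stopped after uptake of one equivalent of hydrogen so that the conjugated C2=C3 bond of the flavone, which is reduced far more slowly, stays.

**Compound list**

1 | 2-hydroxy-4,5-dimethoxyacetophenone | CC(=O)c1cc(OC)c(OC)cc1O | starting material
2 | 3-bromo-2-hydroxy-4,5-dimethoxyacetophenone | CC(=O)c1cc(OC)c(OC)c(Br)c1O | intermediate
3 | 3-bromo-2,4,5-trimethoxyacetophenone | CC(=O)c1cc(OC)c(OC)c(Br)c1OC | intermediate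
4 | 1-[2,4,5-trimethoxy-3-(4,4,5,5-tetramethyl-1,3,2-dioxaborolan-2-yl)phenyl]ethanone | CC(=O)c1cc(OC)c(OC)c(B2OC(C)(C)C(C)(C)O2)c1OC | intermediate
5 | 3-hydroxy-2,4,5-trimethoxyacetophenone | CC(=O)c1cc(OC)c(OC)c(O)c1OC | intermediate
6 | 3-benzyloxy-2,4,5-trimethoxyacetophenone | CC(=O)c1cc(OC)c(OC)c(OCc2ccccc2)c1OC | intermediate
7 | ethyl acetate | CCOC(C)=O | starting material
8 | 1-(3-benzyloxy-2,4,5-trimethoxyphenyl)butane-1,3-dione | CC(=O)CC(=O)c1cc(OC)c(OC)c(OCc2ccccc2)c1OC | intermediate
9 | diethyl oxalate | CCOC(=O)C(=O)OCC | starting material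
10 | ethyl 6-(3-benzyloxy-2,4,5-trimethoxyphenyl)-2,4,6-trioxohexanoate (triketo ester, not isolated) | CCOC(=O)C(=O)CC(=O)CC(=O)c1cc(OC)c(OC)c(OCc2ccccc2)c1OC | intermediate
11 | ethyl 6-(3-benzyloxy-2,4,5-trimethoxyphenyl)-4-oxo-4H-pyran-2-carboxylate | CCOC(=O)c1cc(=O)cc(-c2cc(OC)c(OC)c(OCc3ccccc3)c2OC)o1 | intermediate
12 | 6-(3-benzyloxy-2,4,5-trimethoxyphenyl)-4-oxo-4H-pyran-2-carboxylic acid | OC(=O)c1cc(=O)cc(-c2cc(OC)c(OC)c(OCc3ccccc3)c2OC)o1 | intermediate
13 | 6-(3-benzyloxy-2,4,5-trimethoxyphenyl)-4-oxo-4H-pyran-2-carbonyl chloride | ClC(=O)c1cc(=O)cc(-c2cc(OC)c(OC)c(OCc3ccccc3)c2OC)o1 | intermediate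
14 | trimethylsilyldiazomethane | C[Si](C)(C)C=[N+]=[N-] | starting material
15 | 2-(diazoacetyl)-6-(3-benzyloxy-2,4,5-trimethoxyphenyl)-4H-pyran-4-one | [N-]=[N+]=CC(=O)c1cc(=O)cc(-c2cc(OC)c(OC)c(OCc3ccccc3)c2OC)o1 | intermediate
16 | trimethylsilylacetylene | C#C[Si](C)(C)C | starting material
17 | lithium (trimethylsilyl)acetylide (not isolated) | [Li]C#C[Si](C)(C)C | intermediate
18 | lithium (trimethylsilyl)ethynolate (not isolated) | [Li]OC#C[Si](C)(C)C | intermediate
19 | triisopropyl[(trimethylsilyl)ethynyloxy]silane | C[Si](C)(C)C#CO[Si](C(C)C)(C(C)C)C(C)C | intermediate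
20 | triisopropylsiloxyacetylene | C#CO[Si](C(C)C)(C(C)C)C(C)C | intermediate
21 | 2-(2-oxoethenyl)-6-(3-benzyloxy-2,4,5-trimethoxyphenyl)-4H-pyran-4-one (pyranonylketene, not isolated) | O=C=Cc1cc(=O)cc(-c2cc(OC)c(OC)c(OCc3ccccc3)c2OC)o1 | intermediate
22 | 4-[6-(3-benzyloxy-2,4,5-trimethoxyphenyl)-4-oxo-4H-pyran-2-yl]-3-(triisopropylsiloxy)cyclobut-2-en-1-one (racemic, not isolated) | O=C1C=C(O[Si](C(C)C)(C(C)C)C(C)C)C1c1cc(=O)cc(-c2cc(OC)c(OC)c(OCc3ccccc3)c2OC)o1 | intermediate
23 | 2-[4-oxo-2-(triisopropylsiloxy)buta-1,3-dien-1-yl]-6-(3-benzyloxy-2,4,5-trimethoxyphenyl)-4H-pyran-4-one, ketene arm and pyranone cis on the C=C bond (dienylketene, not isolated) | O=C=C/C(O[Si](C(C)C)(C(C)C)C(C)C)=C\c1cc(=O)cc(-c2cc(OC)c(OC)c(OCc3ccccc3)c2OC)o1 | intermediate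
24 | 2-(3-benzyloxy-2,4,5-trimethoxyphenyl)-7-(triisopropylsiloxy)-4aH-chromene-4,5-dione (keto tautomer of 25, racemic, not isolated) | O=C1C=C(O[Si](C(C)C)(C(C)C)C(C)C)C=C2OC(-c3cc(OC)c(OC)c(OCc4ccccc4)c3OC)=CC(=O)C12 | intermediate
25 | 3'-benzyloxy-5-hydroxy-2',4',5'-trimethoxy-7-(triisopropylsiloxy)flavone | COc1cc(-c2cc(=O)c3c(O)cc(O[Si](C(C)C)(C(C)C)C(C)C)cc3o2)c(OC)c(OCc2ccccc2)c1OC | intermediate
26 | 3'-benzyloxy-5,7-dihydroxy-2',4',5'-trimethoxyflavone | COc1cc(-c2cc(=O)c3c(O)cc(O)cc3o2)c(OC)c(OCc2ccccc2)c1OC | intermediate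
27 | 5,7,3'-trihydroxy-2',4',5'-trimethoxyflavone | COc1cc(-c2cc(=O)c3c(O)cc(O)cc3o2)c(OC)c(O)c1OC | target

**Count**

Total: 15 steps. Longest linear sequence: 13 steps (1 to 27 through steps 1–10 and 13–15); the alkyne branch (steps 11–12) has 2 steps.

**Steps most likely to fail**

1. Step 13. The pyranone has not been tried as the unsaturated partner of this annulation. What may go wrong:
   - light absorbed by the arylpyranone part may trigger ring rearrangement beside nitrogen loss;
   - the ketene may be lost to dimerization or to acylation of the phenol already formed;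
   - the 4π opening may revert without productive 6π closure.

   Fallback: ring C is built onto a bought ring A instead. Setting out from 6, crossed Claisen condensation with diethyl carbonate (NaH, toluene, 80 °C) should give ethyl 3-(3-benzyloxy-2,4,5-trimethoxyphenyl)-3-oxopropanoate F1. Heating F1 with bought phloroglucinol (benzene-1,3,5-triol) without solvent at about 240 °C (Mentzer pyrone synthesis) should acylate the triol at carbon to 1-(3-benzyloxy-2,4,5-trimethoxyphenyl)-3-(2,4,6-trihydroxyphenyl)propane-1,3-dione F2 (not isolated), which cyclodehydrates in the melt. The route is rejoined at 26 and finished by step 15.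

2. Step 12. What may go wrong: methoxide may attack the O-silyl group or add across the electron-rich triple bond instead of cleaving only the C–Si bond, and the volatile, acid-sensitive product may be lost on isolation.

   Fallback: the carbon-bound silicon is carried through the annulation and removed from the arene afterwards. Setting out from 15 and 19, irradiation and warming as in step 13 should lead through ketene 21, the silylated cyclobutenone F3, the silylated dienylketene F4 and the silylated cyclohexadienone F5 (none isolated) to 3'-benzyloxy-5-hydroxy-2',4',5'-trimethoxy-7-(triisopropylsiloxy)-6-(trimethylsilyl)flavone F6. Protodesilylation with CF3CO2H in CH2Cl2 at 0 °C (ipso protonation at the carbon between two oxygen-bearing carbons) should then return 25.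

3. Step 3. What may go wrong: oxidative addition into the bromide flanked by two methoxy groups may be slow, so that protodebromination and protodeboronation outrun the borylation.

   Fallback: stoichiometric halogen–lithium exchange with the ketone masked, in place of catalysis. Setting out from 3, ketalization with ethylene glycol (TsOH, toluene, water removal) should give 2-(3-bromo-2,4,5-trimethoxyphenyl)-2-methyl-1,3-dioxolane F7. Bromine–lithium exchange (n-BuLi, THF, −78 °C) gives [2,3,6-trimethoxy-5-(2-methyl-1,3-dioxolan-2-yl)phenyl]lithium F8 (not isolated), which B(OMe)3 traps as dimethyl [2,3,6-trimethoxy-5-(2-methyl-1,3-dioxolan-2-yl)phenyl]boronate F9 (not isolated). Oxidation with H2O2 and NaOH gives 2,3,6-trimethoxy-5-(2-methyl-1,3-dioxolan-2-yl)phenol F10, and aqueous HCl in THF frees the ketone and returns 5.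

**Further compounds**

F1 | step 13 | ethyl 3-(3-benzyloxy-2,4,5-trimethoxyphenyl)-3-oxopropanoate | CCOC(=O)CC(=O)c1cc(OC)c(OC)c(OCc2ccccc2)c1OC
F2 | step 13 | 1-(3-benzyloxy-2,4,5-trimethoxyphenyl)-3-(2,4,6-trihydroxyphenyl)propane-1,3-dione | O=C(CC(=O)c1c(O)cc(O)cc1O)c1cc(OC)c(OC)c(OCc2ccccc2)c1OC
F3 | step 12 | 4-[6-(3-benzyloxy-2,4,5-trimethoxyphenyl)-4-oxo-4H-pyran-2-yl]-3-(triisopropylsiloxy)-2-(trimethylsilyl)cyclobut-2-en-1-one (racemic) | O=C1C([Si](C)(C)C)=C(O[Si](C(C)C)(C(C)C)C(C)C)C1c1cc(=O)cc(-c2cc(OC)c(OC)c(OCc3ccccc3)c2OC)o1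
F4 | step 12 | 2-[4-oxo-2-(triisopropylsiloxy)-3-(trimethylsilyl)buta-1,3-dien-1-yl]-6-(3-benzyloxy-2,4,5-trimethoxyphenyl)-4H-pyran-4-one, ketene arm and pyranone cis | O=C=C([Si](C)(C)C)/C(O[Si](C(C)C)(C(C)C)C(C)C)=C\c1cc(=O)cc(-c2cc(OC)c(OC)c(OCc3ccccc3)c2OC)o1
F5 | step 12 | 2-(3-benzyloxy-2,4,5-trimethoxyphenyl)-7-(triisopropylsiloxy)-6-(trimethylsilyl)-4aH-chromene-4,5-dione (racemic) | O=C1C([Si](C)(C)C)=C(O[Si](C(C)C)(C(C)C)C(C)C)C=C2OC(-c3cc(OC)c(OC)c(OCc4ccccc4)c3OC)=CC(=O)C12
F6 | step 12 | 3'-benzyloxy-5-hydroxy-2',4',5'-trimethoxy-7-(triisopropylsiloxy)-6-(trimethylsilyl)flavone | COc1cc(-c2cc(=O)c3c(O)c([Si](C)(C)C)c(O[Si](C(C)C)(C(C)C)C(C)C)cc3o2)c(OC)c(OCc2ccccc2)c1OC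
F7 | step 3 | 2-(3-bromo-2,4,5-trimethoxyphenyl)-2-methyl-1,3-dioxolane | CC1(c2cc(OC)c(OC)c(Br)c2OC)OCCO1
F8 | step 3 | [2,3,6-trimethoxy-5-(2-methyl-1,3-dioxolan-2-yl)phenyl]lithium | [Li]c1c(OC)c(OC)cc(C2(C)OCCO2)c1OC
F9 | step 3 | dimethyl [2,3,6-trimethoxy-5-(2-methyl-1,3-dioxolan-2-yl)phenyl]boronate | COB(OC)c1c(OC)c(OC)cc(C2(C)OCCO2)c1OC
F10 | step 3 | 2,3,6-trimethoxy-5-(2-methyl-1,3-dioxolan-2-yl)phenol | CC1(c2cc(OC)c(OC)c(O)c2OC)OCCO1
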